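Ring B is disconnected across C5–C10 and C7–C8, which reveals a [3+3] pairing: C8–C9–C10 as an enone (C8 the carbonyl carbon that becomes the tertiary carbinol, C10 the β-carbon that becomes the quaternary centre) and C5–C6–C7 as an allylsilane that acts twice as a nucleophile. One acid-catalysed tandem Hosomi–Sakurai/carbonyl-ene bicyclization of an acyclic silylated dienone closes ring A (C5–C10) and ring B (C7–C8) and sets C8, C9 and C10 under catalyst control. C13 is bought with methyl hydrogen (R)-3-methylglutarate. C5 is set afterwards by hydrogen-atom-transfer hydrogenation of the C5=C6 alkene left by the ene step.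

Key step: step 7

Remark: atoms carry labdane numbering; the sense of induction of the chiral acid in step 7 cannot be assigned in advance, so the antipode that gives the 10S series is assumed to be taken from a screen of both.

Step 1
Reactants: 1 methyltriphenylphosphonium bromide; 2 (iodomethyl)trimethylsilane; 3 2,2-dimethylpent-4-enal
Product: 7 (2Z)-(4,4-dimethylhepta-2,6-dien-1-yl)trimethylsilane, via methylenetriphenylphosphorane 4 (not isolated), via phosphonium iodide 5 (not isolated), via silyl ylide 6 (not isolated)
Conditions: n-BuLi (1 equiv), THF, 0 °C; 2, rt; n-BuLi (1 equiv), −78 °C; 3, −78 °C to rt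
Reagents that add atoms: none
Why: The ylide is alkylated by 2, the resulting salt is deprotonated again, and Wittig olefination of the non-enolizable neopentyl aldehyde should give the allylsilane, mainly as the Z alkene (this geometry is not carried into the target).

Step 2
Reactants: 8 (3R)-5-methoxy-3-methyl-5-oxopentanoic acid (methyl hydrogen (R)-3-methylglutarate)
Product: 10 (4S)-4-methyloxan-2-one, via (3S)-5-hydroxy-3-methylpentanoic acid 9 (not isolated)
Conditions: LiBH4, THF, 0 °C to rt; then 2 M HCl, rt
Reagents that add atoms: none
Why: Chemoselective borohydride reduction of the ester in the presence of the lithium carboxylate, then acid-induced lactonization, turns the ester arm into C11 and keeps the acid arm as C15, so the untouched stereocentre becomes C13 with the required configuration.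

Step 3
Reactants: 10 (4S)-4-methyloxan-2-one
Product: 12 methyl (3R)-5-iodo-3-methylpentanoate, via trimethylsilyl (3R)-5-iodo-3-methylpentanoate 11 (not isolated)
Conditions: Me3SiI, CHCl3, 60 °C; then MeOH, rt
Reagents that add atoms: iodotrimethylsilane, C[Si](C)(C)I; methanol, CO
Why: Lactone cleavage by iodotrimethylsilane (SN2 attack of iodide at the O–CH2 carbon) followed by acid-catalysed Fischer esterification in methanol should give the iodo ester without touching the stereocentre.

Step 4
Reactants: 12 methyl (3R)-5-iodo-3-methylpentanoate; 13 pentane-2,4-dione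
Product: 14 methyl (3S)-6-acetyl-3-methyl-7-oxooctanoate
Conditions: K2CO3, acetone, reflux (excess 13)
Reagents that add atoms: none
Why: C-alkylation of the acetylacetone enolate by the primary iodide forms the C9–C11 bond, and because the diketone is symmetric no regiochemical question arises later.

Step 5
Reactants: 14 methyl (3S)-6-acetyl-3-methyl-7-oxooctanoate
Product: 15 methyl (3S,6Z)-6-acetyl-3-methyl-7-(trifluoromethylsulfonyloxy)oct-6-enoate
Conditions: NaH, Et2O, 0 °C; then Tf2O, −78 to 0 °C
Reagents that add atoms: trifluoromethanesulfonic anhydride, O=S(=O)(OS(=O)(=O)C(F)(F)F)C(F)(F)F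
Why: O-sulfonylation of the chelated sodium enolate should give the Z vinylogous acyl triflate (enol triflate formation), and the alkene geometry is not relayed because C9 becomes stereogenic only in step 7.

Step 6
Reactants: 7 (2Z)-(4,4-dimethylhepta-2,6-dien-1-yl)trimethylsilane; 15 methyl (3S,6Z)-6-acetyl-3-methyl-7-(trifluoromethylsulfonyloxy)oct-6-enoate
Product: 17 methyl (3S,6Z,12Z)-6-acetyl-3,7,11,11-tetramethyl-14-(trimethylsilyl)tetradeca-6,12-dienoate, via B-alkyl-9-borabicyclononane 16 (not isolated)
Conditions: 9-BBN (1.05 equiv), THF, 0 °C to rt; then 15, Pd(dppf)Cl2 (5 mol %), aq K3PO4, DMF, rt to 50 °C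
Reagents that add atoms: none
Why: 9-BBN hydroborates the terminal vinyl group far faster than the hindered internal allylsilane alkene, and B-alkyl Suzuki–Miyaura coupling with the reactive vinylogous acyl triflate forms C1–C10 with retention of the enol triflate geometry.

Step 7
Reactants: 17 methyl (3S,6Z,12Z)-6-acetyl-3,7,11,11-tetramethyl-14-(trimethylsilyl)tetradeca-6,12-dienoate
Product: 20 methyl (8R,9R,10R,13S)-8-hydroxylabd-5-en-15-oate (8α-OH, 10β-methyl), via silyl enol ether 18 (not isolated), via trimethylsilyl ether 19 (not isolated)
Conditions: chiral imidodiphosphorimidate Brønsted acid (IDPi, one antipode, 5 mol %), allyltrimethylsilane (5 mol %), CH2Cl2, −78 °C; then i-PrOH (10 mol %), −78 to −30 °C; then 1 M HCl, THF, 0 °C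
Reagents that add atoms: none
Why: Proposed new method: the silylium form of the confined chiral acid O-silylates enone 17 to a 1-siloxyallyl cation, whose C10 terminus is attacked by the γ-carbon C5 of the allylsilane (anti SE2′; ring A closes 6-exo-trig at both π-systems through a chair with the C20 methyl axial and the two alkenyl arms equatorial) to give silyl enol ether 18; the catalytic proton released by 2-propanol then converts 18 into the silyl-activated C8 ketone, whose carbonyl carbon is attacked by the terminal vinyl carbon C7 while H5 passes suprafacially to the carbonyl oxygen (carbonyl-ene; ring B closes 6-exo at the carbonyl and 6-endo at the vinyl group), and loss of the oxygen-bound proton returns the acid and leaves silyl ether 19. The closest known reaction type is the Lewis-acid tandem Hosomi–Sakurai/carbonyl-ene annulation of allylsilane-bearing 2-alkylidene-1,3-dicarbonyl compounds, together with silylium-based asymmetric counteranion-directed Hosomi–Sakurai and Mukaiyama–Michael additions; new are the simple tetrasubstituted enone, the proton relay and catalyst control of a quaternary centre. C10 and the transient C5 centre are set by the chiral counteranion, which selects the enone face, and their mutual arrangement (H5 anti to C20) by the chair. C9 is set by protonation of 18 under Curtin–Hammett control, the epimer with the side chain pseudo-equatorial in the ene transition state reacting faster. C8 is set by the ene geometry, since its oxygen must sit on the α-face next to H5, which places the C17 methyl β. The step needs conjugate rather than carbonyl attack and C5 rather than C7 as the first nucleophilic carbon, both secured by the six-membered tether and the β-silyl effect, and it needs reagent control of the absolute sense, for which the remote C13 centre offers no competition.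

Step 8
Reactants: 20 methyl (8R,9R,10R,13S)-8-hydroxylabd-5-en-15-oate
Product: 21 methyl (5S,8R,9R,10S,13S)-8-hydroxylabdan-15-oate (methyl labdanolate)
Conditions: Mn(dpm)3 (10 mol %; dpm = dipivaloylmethanate), PhSiH3, t-BuOOH, i-PrOH, rt
Reagents that add atoms: none
Why: Metal-hydride hydrogen-atom-transfer hydrogenation places a hydrogen atom on C6 and quenches the tertiary C5 radical, flanked by two quaternary carbons, from the α-face opposite the axial C19 and C20 methyls, which should give the thermodynamically favoured trans-decalin and so set C5.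

Step 9
Reactants: 21 methyl (5S,8R,9R,10S,13S)-8-hydroxylabdan-15-oate
Product: 22 (5S,8R,9R,10S,13S)-8-hydroxylabdan-15-oic acid (labdanolic acid)
Conditions: LiOH, THF/MeOH/H2O, rt; then dilute HCl
Reagents that add atoms: lithium hydroxide, [Li+].[OH-]
Why: Saponification of the unhindered methyl ester leaves the tertiary alcohol and all stereocentres untouched (C13 is β to the carbonyl and cannot epimerize).

Step 10
Reactants: 22 (5S,8R,9R,10S,13S)-8-hydroxylabdan-15-oic acid
Product: 24 (5S,8R,9R,10S,13S)-8-formyloxylabdan-15-oic acid, via mixed formic anhydride 23 (not isolated)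
Conditions: acetic formic anhydride (excess), pyridine, DMAP (cat.), CH2Cl2, 0 °C to rt; then H2O/THF, rt
Reagents that add atoms: acetic formic anhydride, CC(=O)OC=O
Why: O-formylation with the mixed anhydride transfers the smallest acyl group to the hindered tertiary 8α-hydroxyl without breaking the C8–O bond (retention), and the formic mixed anhydride formed at C15 is hydrolysed selectively in the neutral aqueous work-up.

Compound list
1 | methyltriphenylphosphonium bromide | C[P+](c1ccccc1)(c1ccccc1)c1ccccc1.[Br-] | starting material
2 | (iodomethyl)trimethylsilane | C[Si](C)(C)CI | starting material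
3 | 2,2-dimethylpent-4-enal | C=CCC(C)(C)C=O | starting material
4 | methylenetriphenylphosphorane | C=P(c1ccccc1)(c1ccccc1)c1ccccc1 | intermediate (not isolated)
5 | [2-(trimethylsilyl)ethyl]triphenylphosphonium iodide | C[Si](C)(C)CC[P+](c1ccccc1)(c1ccccc1)c1ccccc1.[I-] | intermediate (not isolated)
6 | [2-(trimethylsilyl)ethylidene]triphenylphosphorane | C[Si](C)(C)CC=P(c1ccccc1)(c1ccccc1)c1ccccc1 | intermediate (not isolated)
7 | (2Z)-(4,4-dimethylhepta-2,6-dien-1-yl)trimethylsilane | C=CCC(C)(C)/C=C\C[Si](C)(C)C | intermediate
8 | (3R)-5-methoxy-3-methyl-5-oxopentanoic acid | OC(=O)C[C@@H](C)CC(=O)OC | starting material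
9 | (3S)-5-hydroxy-3-methylpentanoic acid | OC(=O)C[C@@H](C)CCO | intermediate (not isolated)
10 | (4S)-4-methyloxan-2-one | O=C1C[C@@H](C)CCO1 | intermediate
11 | trimethylsilyl (3R)-5-iodo-3-methylpentanoate | C[Si](C)(C)OC(=O)C[C@@H](C)CCI | intermediate (not isolated)
12 | methyl (3R)-5-iodo-3-methylpentanoate | COC(=O)C[C@@H](C)CCI | intermediate
13 | pentane-2,4-dione | CC(=O)CC(C)=O | starting material
14 | methyl (3S)-6-acetyl-3-methyl-7-oxooctanoate | COC(=O)C[C@@H](C)CCC(C(C)=O)C(C)=O | intermediate
15 | methyl (3S,6Z)-6-acetyl-3-methyl-7-(trifluoromethylsulfonyloxy)oct-6-enoate | COC(=O)C[C@@H](C)CC/C(C(C)=O)=C(\C)OS(=O)(=O)C(F)(F)F | intermediate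
16 | 9-[(5Z)-4,4-dimethyl-7-(trimethylsilyl)hept-5-en-1-yl]-9-borabicyclo[3.3.1]nonane | C[Si](C)(C)C/C=C\C(C)(C)CCCB1C2CCCC1CCC2 | intermediate (not isolated)
17 | methyl (3S,6Z,12Z)-6-acetyl-3,7,11,11-tetramethyl-14-(trimethylsilyl)tetradeca-6,12-dienoate | COC(=O)C[C@@H](C)CC/C(C(C)=O)=C(\C)CCCC(C)(C)/C=C\C[Si](C)(C)C | intermediate
18 | methyl (3S)-3-methyl-6-[(1S,2S)-1,3,3-trimethyl-2-vinylcyclohexyl]-7-(trimethylsilyloxy)oct-6-enoate (enol ether geometry not defined) | COC(=O)C[C@@H](C)CCC(=C(C)O[Si](C)(C)C)[C@@]1(C)CCCC(C)(C)[C@@H]1C=C | intermediate (not isolated)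
19 | methyl (8R,9R,10R,13S)-8-(trimethylsilyloxy)labd-5-en-15-oate | COC(=O)C[C@@H](C)CC[C@@H]1[C@@]2(C)CCCC(C)(C)C2=CC[C@@]1(C)O[Si](C)(C)C | intermediate (not isolated)
20 | methyl (8R,9R,10R,13S)-8-hydroxylabd-5-en-15-oate | COC(=O)C[C@@H](C)CC[C@@H]1[C@@]2(C)CCCC(C)(C)C2=CC[C@@]1(C)O | intermediate
21 | methyl (5S,8R,9R,10S,13S)-8-hydroxylabdan-15-oate | COC(=O)C[C@@H](C)CC[C@@H]1[C@@]2(C)CCCC(C)(C)[C@@H]2CC[C@@]1(C)O | intermediate
22 | (5S,8R,9R,10S,13S)-8-hydroxylabdan-15-oic acid | OC(=O)C[C@@H](C)CC[C@@H]1[C@@]2(C)CCCC(C)(C)[C@@H]2CC[C@@]1(C)O | intermediate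
23 | (5S,8R,9R,10S,13S)-8-formyloxylabdan-15-oic formic anhydride | O=COC(=O)C[C@@H](C)CC[C@@H]1[C@@]2(C)CCCC(C)(C)[C@@H]2CC[C@@]1(C)OC=O | intermediate (not isolated)
24 | (5S,8R,9R,10S,13S)-8-formyloxylabdan-15-oic acid | C[C@@H](CC[C@@H]1[C@@]2(C)CCCC(C)(C)[C@@H]2CC[C@@]1(C)OC=O)CC(=O)O | target

Total steps: 10. Longest linear sequence: 9 steps (steps 2 to 10, from 8).

Steps most likely to fail

Step 7 (Proposed new method). Three processes threaten it. The twisted tetrasubstituted enone may be too poor an acceptor, so that protodesilylation of the allylsilane outruns ring A closure. The chiral anion may discriminate the enone faces poorly, giving both ring series as diastereomers through C13. The second stage may end in elimination or cationic rearrangement instead of the ene closure. The fallback makes the two bonds in two flasks with known reactions. It sets out from 17: intramolecular Hosomi–Sakurai cyclization with EtAlCl2 in toluene at −78 °C and aqueous work-up should give the vinyl ketone methyl (3S,6R)-3-methyl-7-oxo-6-[(1S,2S)-1,3,3-trimethyl-2-vinylcyclohexyl]octanoate F1. Carbonyl-ene cyclization of F1 with Me2AlCl in CH2Cl2 (−78 to 0 °C) then returns to the route at 20. Without catalyst control, 20 must be separated from its C9 epimer and from the ring-enantiomeric series by chromatography, or by crystallization at the stage of acid 22.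

Step 8. Hydrogen-atom transfer to the shielded C5=C6 alkene may be slow, or the C5 radical may be quenched from the β-face and give the cis-fused ring system. The fallback replaces radical hydrogenation by hydroxyl-directed hydrogenation: from 20, [Ir(cod)(PCy3)(py)]PF6 and H2 in CH2Cl2, in which the 8α-hydroxyl binds iridium and both hydrogens are delivered to the α-face, returning at 21. No new compound is made.

Step 10. Acylation of the hindered tertiary hydroxyl may stay incomplete, and the formate may be lost or eliminated while the C15 mixed anhydride is hydrolysed. The fallback changes the protecting-group logic so that no free acid is present during formylation. From 22, benzyl bromide and K2CO3 in DMF should give benzyl (5S,8R,9R,10S,13S)-8-hydroxylabdan-15-oate F2. Forcing formylation with acetic formic anhydride, pyridine and DMAP should give benzyl (5S,8R,9R,10S,13S)-8-formyloxylabdan-15-oate F3. Neutral hydrogenolysis (H2, Pd/C, ethyl acetate) then returns to the route at 24.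

Further compounds
F1 | step 7 | methyl (3S,6R)-3-methyl-7-oxo-6-[(1S,2S)-1,3,3-trimethyl-2-vinylcyclohexyl]octanoate | COC(=O)C[C@@H](C)CC[C@@H](C(C)=O)[C@@]1(C)CCCC(C)(C)[C@@H]1C=C
F0 | step 8 | none | none
F2 | step 10 | benzyl (5S,8R,9R,10S,13S)-8-hydroxylabdan-15-oate | O=C(OCc1ccccc1)C[C@@H](C)CC[C@@H]1[C@@]2(C)CCCC(C)(C)[C@@H]2CC[C@@]1(C)O
F3 | step 10 | benzyl (5S,8R,9R,10S,13S)-8-formyloxylabdan-15-oate | O=C(OCc1ccccc1)C[C@@H](C)CC[C@@H]1[C@@]2(C)CCCC(C)(C)[C@@H]2CC[C@@]1(C)OC=O
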